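**Retrosynthetic overview**
- Ring A (the pyran) is closed last, by acid, from a ring B dienone that already carries C1 as an acetal and C3/C4 as a silyl enol ether. No redox step is needed.
- Ring B, a 6-acyloxy-6-methylcyclohexa-2,4-dienone with all four oxygenated carbons (C5–C8) and the C7 butanoate in place, comes from a two-carbon ring expansion: an alkyne is inserted into the acyl–alkenyl bond of a cyclobutenone.
- The cyclobutenone is squaric acid + MeLi + butanoyl chloride (C7 is made here and resolved). The alkyne is 3,3-dimethoxypropyne + DMF + 2,3-dihydrofuran + MeI.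
- Ring order: four-membered ring (from squaric acid), then ring B by ring expansion, then ring A by cyclisation.

Assumption: the stereocentre in the SMILES is read as (7R) in 6H-isochromene numbering (C1, O2, C3 … C8a), and 3,3-dimethoxyprop-1-yne is taken as a catalogue compound.

Step 1
Reactants: 1 3,3-dimethoxyprop-1-yne
Product: 3 4,4-dimethoxybut-2-ynal, via lithium acetylide 2 (not isolated)
Conditions: n-BuLi (1.05 equiv), THF, −78 °C; DMF (1.5 equiv), −78 → 0 °C; inverse quench into cold aq. KH2PO4/MTBE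
Reagents that add atoms: N,N-dimethylformamide, CN(C)C=O
Why: Deprotonation of the terminal alkyne and formylation of the acetylide with DMF is the standard route to ynals, and the buffered inverse quench keeps the liberated amine from adding to the product.

Step 2
Reactants: 4 2,3-dihydrofuran; 3 4,4-dimethoxybut-2-ynal
Product: 7 5-(1,4,4-trimethoxybut-2-yn-1-yl)-2,3-dihydrofuran, via 5-lithio-2,3-dihydrofuran 5 (not isolated), via lithium alkoxide adduct 6 (not isolated)
Conditions: 4 (1.2 equiv), t-BuLi (1.1 equiv), THF, −78 → 0 °C; 3, −78 °C; MeI (3 equiv), DMPU, −78 °C → rt; chromatography on Et3N-deactivated silica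
Reagents that add atoms: iodomethane, CI
Why: α-Lithiated dihydrofuran is an established acyl-anion equivalent that adds 1,2 to the ynal, and the alkoxide is O-methylated in the same flask (Williamson etherification); the new carbinol centre is racemic and is erased in step 3.

Step 3
Reactants: 7 5-(1,4,4-trimethoxybut-2-yn-1-yl)-2,3-dihydrofuran
Product: 9 (Z)-5,8-bis(tert-butyldimethylsilyloxy)-1,1,4-trimethoxyoct-4-en-2-yne, via hydroxy ketone 8 (not isolated)
Conditions: (i) 0.1 M HCl, THF–H2O, 0 °C, then NaHCO3 work-up; (ii) TBSOTf (2.4 equiv), Et3N (4 equiv), CH2Cl2, −78 → 0 °C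
Reagents that add atoms: water, O; tert-butyldimethylsilyl trifluoromethanesulfonate, CC(C)(C)[Si](C)(C)OS(=O)(=O)C(F)(F)F
Why: Acid hydrolysis of the cyclic enol ether (much faster than that of the alkynyl acetal) unveils the γ-hydroxy ketone, and soft enolisation with silyl triflate/Et3N removes the doubly activated α-hydrogen to give the alkyne-conjugated silyl enol ether while silylating the primary alcohol, so the racemic centre of 7 becomes sp2 (the alkene geometry has no consequence later).

Step 4
Reactants: 10 squaric acid (3,4-dihydroxycyclobut-3-ene-1,2-dione)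
Product: 11 3,4-di-tert-butoxycyclobut-3-ene-1,2-dione
Conditions: tert-butyl 2,2,2-trichloroacetimidate (2.6 equiv), CH2Cl2–cyclohexane, rt, 24 h
Reagents that add atoms: tert-butyl 2,2,2-trichloroacetimidate, CC(C)(C)OC(=N)C(Cl)(Cl)Cl
Why: Squaric acid is acidic enough to protonate the imidate and the ion pair collapses to the tert-butyl vinylogous ester (trichloroacetimidate O-alkylation), giving acid-labile protection for the future O5 and O6.

Step 5
Reactants: 11 3,4-di-tert-butoxycyclobut-3-ene-1,2-dione; 12 butanoyl chloride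
Product: 14 (±)-2,3-di-tert-butoxy-1-methyl-4-oxocyclobut-2-en-1-yl butanoate, via lithium alkoxide 13 (not isolated)
Conditions: MeLi (1.05 equiv), THF, −78 °C, 30 min; 12 (1.3 equiv), −78 → −20 °C
Reagents that add atoms: methyllithium, [Li]C
Why: 1,2-Addition of one equivalent of an organolithium to a squarate diester is the classical entry to 4-hydroxycyclobutenones and the tertiary alkoxide is acylated in situ, so the quaternary carbinol (future C7) with its natural ester is made in one flask, as a racemate.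

Step 6
Reactants: 14 (±)-2,3-di-tert-butoxy-1-methyl-4-oxocyclobut-2-en-1-yl butanoate
Product: 15 (S)-2,3-di-tert-butoxy-1-methyl-4-oxocyclobut-2-en-1-yl butanoate
Conditions: preparative chiral SFC (amylose tris(3,5-dimethylphenylcarbamate) phase, CO2/i-PrOH); configuration confirmed by VCD
Reagents that add atoms: none
Why: Resolution on a chiral stationary phase gives the (S)-enantiomer of this small, early intermediate, whose spatial arrangement is that of (7R) in the target (the descriptor changes only because the ring neighbours change CIP rank), so no stereocentre has to be created later.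

Step 7
Reactants: 15 (S)-2,3-di-tert-butoxy-1-methyl-4-oxocyclobut-2-en-1-yl butanoate; 9 (Z)-5,8-bis(tert-butyldimethylsilyloxy)-1,1,4-trimethoxyoct-4-en-2-yne
Product: 16 (S)-2,3-di-tert-butoxy-4-[(Z)-2,5-bis(tert-butyldimethylsilyloxy)-1-methoxypent-1-en-1-yl]-5-(dimethoxymethyl)-1-methyl-6-oxocyclohexa-2,4-dien-1-yl butanoate
Conditions: 15 (1.0 equiv), 9 (1.3 equiv, slow addition), Ni(cod)2 (bis(1,5-cyclooctadiene)nickel, 10 mol%), PPh3 (30 mol%), toluene, 25 → 50 °C
Reagents that add atoms: none
Why: Proposed new method: zerovalent nickel binds the strained ketone of 15 and the alkyne of 9 and joins them by oxidative cyclisation, the carbonyl carbon bonding to the alkyne carbon remote from the coordinating enol-ether alkene (this sets the regiochemistry); β-carbon elimination then opens the four-membered ring at the acyl–alkenyl bond (an alkenylnickel forms rather than a tertiary alkylnickel, so the bond to the quaternary carbinol is kept) and C(sp2)–C(sp2) reductive elimination closes the six-membered dienone with C7 never touched and therefore retained; the closest known reactions are the nickel-catalysed two-carbon ring expansion of cyclobutanones and azetidin-3-ones by alkyne or 1,3-enyne insertion and the nickel-catalysed acyl–aryl bond cleavage of benzocyclobutenones, none shown on a monocyclic cyclobutenone with an ester-bearing quaternary α-carbon.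

Step 8
Reactants: 16 (S)-2,3-di-tert-butoxy-4-[(Z)-2,5-bis(tert-butyldimethylsilyloxy)-1-methoxypent-1-en-1-yl]-5-(dimethoxymethyl)-1-methyl-6-oxocyclohexa-2,4-dien-1-yl butanoate
Product: 18 (7R)-5-hydroxy-3-(3-hydroxypropyl)-4-methoxy-7-methyl-6,8-dioxo-7,8-dihydro-6H-isochromen-7-yl butanoate, via silyl ether 17 (not isolated)
Conditions: (i) TFA (10 equiv), anisole (5 equiv), dry CH2Cl2, −20 → 0 °C; (ii) THF–H2O added, rt; pH 7 buffer work-up
Reagents that add atoms: none
Why: Acid ionises the acetal to an oxocarbenium ion that is captured by the silyl enol ether oxygen (six-membered O-cyclisation, since C-attack would need a four-membered ring), loss of the second methanol gives the 2-benzopyrylium ion, and SN1 loss of both tert-butyl groups plus hydrolysis of the silyl ether leave the neutral 6H-isochromene-6,8-dione (pyrylium-type cyclocondensation as used for azaphilone cores), with C7 untouched.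

**Compound list**
1 | 3,3-dimethoxyprop-1-yne | C#CC(OC)OC | starting material
2 | lithium 3,3-dimethoxyprop-1-yn-1-ide | [Li]C#CC(OC)OC | intermediate
3 | 4,4-dimethoxybut-2-ynal | O=CC#CC(OC)OC | intermediate
4 | 2,3-dihydrofuran | C1CC=CO1 | starting material
5 | 5-lithio-2,3-dihydrofuran | [Li]C1=CCCO1 | intermediate
6 | lithium 1-(4,5-dihydrofuran-2-yl)-4,4-dimethoxybut-2-yn-1-olate (racemic) | [Li]OC(C#CC(OC)OC)C1=CCCO1 | intermediate
7 | 5-(1,4,4-trimethoxybut-2-yn-1-yl)-2,3-dihydrofuran (racemic) | COC(C#CC(OC)OC)C1=CCCO1 | intermediate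
8 | 8-hydroxy-1,1,4-trimethoxyoct-2-yn-5-one (racemic) | COC(C#CC(OC)OC)C(=O)CCCO | intermediate
9 | (Z)-5,8-bis(tert-butyldimethylsilyloxy)-1,1,4-trimethoxyoct-4-en-2-yne | CO/C(C#CC(OC)OC)=C(\O[Si](C)(C)C(C)(C)C)CCCO[Si](C)(C)C(C)(C)C | intermediate
10 | squaric acid (3,4-dihydroxycyclobut-3-ene-1,2-dione) | OC1=C(O)C(=O)C1=O | starting material
11 | 3,4-di-tert-butoxycyclobut-3-ene-1,2-dione | CC(C)(C)OC1=C(OC(C)(C)C)C(=O)C1=O | intermediate
12 | butanoyl chloride | CCCC(Cl)=O | starting material
13 | lithium 2,3-di-tert-butoxy-1-methyl-4-oxocyclobut-2-en-1-olate (racemic) | [Li]OC1(C)C(=O)C(OC(C)(C)C)=C1OC(C)(C)C | intermediate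
14 | (±)-2,3-di-tert-butoxy-1-methyl-4-oxocyclobut-2-en-1-yl butanoate | CCCC(=O)OC1(C)C(=O)C(OC(C)(C)C)=C1OC(C)(C)C | intermediate
15 | (S)-2,3-di-tert-butoxy-1-methyl-4-oxocyclobut-2-en-1-yl butanoate | CCCC(=O)O[C@]1(C)C(=O)C(OC(C)(C)C)=C1OC(C)(C)C | intermediate
16 | (S)-2,3-di-tert-butoxy-4-[(Z)-2,5-bis(tert-butyldimethylsilyloxy)-1-methoxypent-1-en-1-yl]-5-(dimethoxymethyl)-1-methyl-6-oxocyclohexa-2,4-dien-1-yl butanoate | CCCC(=O)O[C@]1(C)C(=O)C(C(OC)OC)=C(/C(OC)=C(/O[Si](C)(C)C(C)(C)C)CCCO[Si](C)(C)C(C)(C)C)C(OC(C)(C)C)=C1OC(C)(C)C | intermediate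
17 | (7R)-3-[3-(tert-butyldimethylsilyloxy)propyl]-5-hydroxy-4-methoxy-7-methyl-6,8-dioxo-7,8-dihydro-6H-isochromen-7-yl butanoate | CCCC(=O)O[C@]1(C)C(=O)C2=COC(CCCO[Si](C)(C)C(C)(C)C)=C(OC)C2=C(O)C1=O | intermediate
18 | (7R)-5-hydroxy-3-(3-hydroxypropyl)-4-methoxy-7-methyl-6,8-dioxo-7,8-dihydro-6H-isochromen-7-yl butanoate | CCCC(=O)O[C@]1(C)C(=O)C2=COC(CCCO)=C(OC)C2=C(O)C1=O | target

**Step count:** 8 steps in total. Longest linear sequence: 5 steps (1, 2, 3, 7, 8; the branch 4, 5, 6, 7, 8 is equally long).

**Steps most likely to fail**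

Step 7 (the proposed new ring expansion). The hindered vinylogous-ester ketone may not react. Nickel may instead open the acyl–quaternary-carbon bond to a vinylketene complex, which would give the 2,5-dienone isomer and racemise C7, so the ee of 16 is checked by SFC. The α-acyloxy C–O bond may also be attacked. The fallback uses known chemistry, sets out from 11 (with 9) and comes back at 17. Compound 11 is converted with MeLi into 13, and trifluoroacetic anhydride then gives 3-tert-butoxy-4-methylcyclobut-3-ene-1,2-dione F1. LiAlH(OtBu)3 reduces the carbonyl next to the alkoxy-bearing carbon to 3-tert-butoxy-4-hydroxy-2-methylcyclobut-2-en-1-one F2, which is silylated (TBSCl, imidazole) to the silyl ether F3. The established Ni(cod)2-catalysed benzannulation of cyclobutenones with alkynes joins F3 and 9 to the pentasubstituted phenol F4 (any regioisomer is separated). Stabilised 2-iodoxybenzoic acid then delivers oxygen to the methyl-bearing ortho carbon (ortho-selective hydroxylative dearomatisation) to give the racemic o-quinol F5. Butanoyl chloride/DMAP gives the racemic butanoate F6, and chiral SFC gives the (S)-butanoate F7. The conditions of step 8 convert F7 into 17 and then 18; the silyl enol ether at O5 is cleaved in place of the tert-butyl ether.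

Step 8 (ring A closure and global deprotection). If the silyl enol ether is protonated and the C5 oxygen freed before ring A has closed, the C5 enol can condense with the C3 ketone to a furan. The fallback sets out from 16 and comes back at 17, closing the ring under neutral conditions first. LiBF4 in wet MeCN hydrolyses only the acetal to the aldehyde F8. Warming in toluene (60 °C) closes the dienal onto the silyl enol ether by oxa-6π electrocyclisation to the 2H-pyran silyl ketal F9 (C3 epimers). TFA in CH2Cl2 then expels silanol and both tert-butyl groups to give 17.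

Step 3 (hydrolysis and double silylation). The β,γ-alkynyl ketone 8 can isomerise to the allenone, and its hemiketal form can divert the silylation. The fallback sets out from 8 and comes back at 18, using the side-chain oxygen itself as the enol ether. MsCl/Et3N gives the keto mesylate F10. DBU closes the enolate oxygen onto the mesylate (5-exo-tet O-alkylation, favoured over enol-endo C-alkylation) to give the silicon-free cyclic enol ether enyne F11, which is handled base-washed because acid returns it to the endocyclic isomer. Step 7 conditions with 15 give the dienone F12. Aqueous TFA then hydrolyses the acetal, the dienal closes onto the enol ether, and ionisation of the resulting spiroketal with loss of both tert-butyl groups gives 18.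

Further compounds
F1 | step 7 | 3-tert-butoxy-4-methylcyclobut-3-ene-1,2-dione | CC1=C(OC(C)(C)C)C(=O)C1=O
F2 | step 7 | (±)-3-tert-butoxy-4-hydroxy-2-methylcyclobut-2-en-1-one | CC1=C(OC(C)(C)C)C(O)C1=O
F3 | step 7 | (±)-3-tert-butoxy-4-(tert-butyldimethylsilyloxy)-2-methylcyclobut-2-en-1-one | CC1=C(OC(C)(C)C)C(O[Si](C)(C)C(C)(C)C)C1=O
F4 | step 7 | 3-tert-butoxy-4-(tert-butyldimethylsilyloxy)-5-[(Z)-2,5-bis(tert-butyldimethylsilyloxy)-1-methoxypent-1-en-1-yl]-6-(dimethoxymethyl)-2-methylphenol | Cc1c(O)c(C(OC)OC)c(/C(OC)=C(/O[Si](C)(C)C(C)(C)C)CCCO[Si](C)(C)C(C)(C)C)c(O[Si](C)(C)C(C)(C)C)c1OC(C)(C)C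
F5 | step 7 | (±)-3-tert-butoxy-4-(tert-butyldimethylsilyloxy)-5-[(Z)-2,5-bis(tert-butyldimethylsilyloxy)-1-methoxypent-1-en-1-yl]-6-(dimethoxymethyl)-2-hydroxy-2-methylcyclohexa-3,5-dien-1-one | CC1(O)C(=O)C(C(OC)OC)=C(/C(OC)=C(/O[Si](C)(C)C(C)(C)C)CCCO[Si](C)(C)C(C)(C)C)C(O[Si](C)(C)C(C)(C)C)=C1OC(C)(C)C
F6 | step 7 | (±)-2-tert-butoxy-3-(tert-butyldimethylsilyloxy)-4-[(Z)-2,5-bis(tert-butyldimethylsilyloxy)-1-methoxypent-1-en-1-yl]-5-(dimethoxymethyl)-1-methyl-6-oxocyclohexa-2,4-dien-1-yl butanoate | CCCC(=O)OC1(C)C(=O)C(C(OC)OC)=C(/C(OC)=C(/O[Si](C)(C)C(C)(C)C)CCCO[Si](C)(C)C(C)(C)C)C(O[Si](C)(C)C(C)(C)C)=C1OC(C)(C)C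
F7 | step 7 | (S)-2-tert-butoxy-3-(tert-butyldimethylsilyloxy)-4-[(Z)-2,5-bis(tert-butyldimethylsilyloxy)-1-methoxypent-1-en-1-yl]-5-(dimethoxymethyl)-1-methyl-6-oxocyclohexa-2,4-dien-1-yl butanoate | CCCC(=O)O[C@]1(C)C(=O)C(C(OC)OC)=C(/C(OC)=C(/O[Si](C)(C)C(C)(C)C)CCCO[Si](C)(C)C(C)(C)C)C(O[Si](C)(C)C(C)(C)C)=C1OC(C)(C)C
F8 | step 8 | (S)-2,3-di-tert-butoxy-4-[(Z)-2,5-bis(tert-butyldimethylsilyloxy)-1-methoxypent-1-en-1-yl]-5-formyl-1-methyl-6-oxocyclohexa-2,4-dien-1-yl butanoate | CCCC(=O)O[C@]1(C)C(=O)C(C=O)=C(/C(OC)=C(/O[Si](C)(C)C(C)(C)C)CCCO[Si](C)(C)C(C)(C)C)C(OC(C)(C)C)=C1OC(C)(C)C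
F9 | step 8 | (7S)-5,6-di-tert-butoxy-3-(tert-butyldimethylsilyloxy)-3-[3-(tert-butyldimethylsilyloxy)propyl]-4-methoxy-7-methyl-8-oxo-7,8-dihydro-3H-isochromen-7-yl butanoate (C3 epimers) | CCCC(=O)O[C@]1(C)C(=O)C2=COC(CCCO[Si](C)(C)C(C)(C)C)(O[Si](C)(C)C(C)(C)C)C(OC)=C2C(OC(C)(C)C)=C1OC(C)(C)C
F10 | step 3 | (±)-5,8,8-trimethoxy-4-oxooct-6-yn-1-yl methanesulfonate | COC(C#CC(OC)OC)C(=O)CCCOS(C)(=O)=O
F11 | step 3 | (Z)-2-(1,4,4-trimethoxybut-2-yn-1-ylidene)oxolane | CO/C(C#CC(OC)OC)=C1/CCCO1
F12 | step 3 | (S)-2,3-di-tert-butoxy-5-(dimethoxymethyl)-4-[(Z)-methoxy(oxolan-2-ylidene)methyl]-1-methyl-6-oxocyclohexa-2,4-dien-1-yl butanoate | CCCC(=O)O[C@]1(C)C(=O)C(C(OC)OC)=C(/C(OC)=C2\CCCO2)C(OC(C)(C)C)=C1OC(C)(C)C
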